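**Retrosynthetic overview**

1. The strategy rests on the para-phenylene (six arene carbons, O on Ar-C1, CH2 on Ar-C4) inside the 13-membered ring C8–O–Ar(C1…C4)–CH2–C5′–C4′=C3′–C1′(=O)–C9–C7. This arene must bend, so its six carbons are made last.
2. Hydroxy lactam ⇐ 2,4-disubstituted furan (singlet oxygen, then NH3) ⇐ debromination ⇐ arene and macrocycle together, by [4+2] addition of the C8 ethynyl ether to a tethered 3-bromo-2-pyrone and loss of CO2.
3. Precursor ⇐ C1′ acid chloride of the tricyclic core + a 4-stannylfuran carrying the bromopyrone arm (from 3-bromofuran and coumalic acid); the ynol ether comes from the C8 alcohol and trichloroethylene.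
4. Rings B and C ⇐ one intramolecular Diels–Alder reaction of a (Z)-enoate with an (E,E)-dienylboronate held on ring A; the C3 vinyl group ⇐ C–B → C–O → palladium-catalysed vinylation with inversion.
5. Ring A ⇐ (R)-pulegone via (R)-5-methylcyclohexenone (cuprate/aldol sets C11, C10, C8; enolate methylation sets C15). Ring order: A, then B and C together, then arene and 13-membered ring together, lactam last.

Key step: step 30

Labels: ring A = C10–C15 (CH3 on C11, C13, C15), ring B = C6, C7, C8, C10, C15 (O on C8), ring C = C3 (vinyl), C4=C5 (CH3 on C5), C6, C7, C9 (acyl); C1′ = ketone carbon on C9.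
Assumption: the hemiaminal carbon C5′ equilibrates by ring–chain tautomerism, and the configuration of the target is taken to be the thermodynamic one inside the macrocycle.

**Route**

Step 1
Reactants: 1 (R)-(+)-pulegone
Product: 2 pulegone oxide (spiro epoxide, both epoxide diastereomers)
Conditions: 30% aq. H2O2, LiOH, MeOH, 0 °C to rt
Reagents that add atoms: hydrogen peroxide, OO
Why: Weitz–Scheffer nucleophilic epoxidation of the enone, in which the methyl-bearing centre (future C13) is untouched and the epoxide configuration is irrelevant because that carbon is degraded in the next step.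

Step 2
Reactants: 2 pulegone oxide
Product: 3 (5R)-5-methyl-2-(phenylsulfanyl)cyclohexan-1-one (C2 epimers)
Conditions: PhSH, NaH (cat.), THF, reflux
Reagents that add atoms: thiophenol, Sc1ccccc1
Why: Thiolate opening of the α,β-epoxy ketone at the α-carbon followed by retro-aldol loss of acetone should give the α-sulfanyl ketone.

Step 3
Reactants: 3 (5R)-5-methyl-2-(phenylsulfanyl)cyclohexan-1-one
Product: 5 (R)-5-methylcyclohex-2-en-1-one, via sulfoxide 4 (not isolated)
Conditions: mCPBA, CH2Cl2, −78 °C; then CaCO3, toluene, 110 °C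
Reagents that add atoms: none
Why: Sulfide oxidation and thermal syn-elimination of the sulfoxide (sulfoxide pyrolysis) should place the double bond regiospecifically between C2 and C3.

Step 4
Reactants: 5 (R)-5-methylcyclohex-2-en-1-one; 6 (tert-butyldimethylsilyloxy)acetaldehyde
Product: 8 ring A aldol adduct 2-[1-hydroxy-2-(tert-butyldimethylsilyloxy)ethyl]-3,5-dimethylcyclohexan-1-one (C10/C11 trans; C11/C13 trans; C10/C8 anti), via chlorozinc enolate 7 (not isolated)
Conditions: Me2CuLi (from MeLi and CuI), Et2O, −78 to −20 °C; ZnCl2, THF, −78 °C; then 6, −78 °C; aq. NH4Cl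
Reagents that add atoms: lithium dimethylcuprate, [Li+].C[Cu-]C
Why: Cuprate conjugate addition anti to the C13 methyl sets C11, and the regiodefined zinc enolate then undergoes an aldol addition anti to the new methyl through a closed Zimmerman–Traxler transition state of the ring (E)-enolate, which should set C10 and the anti C10/C8 relationship.

Step 5
Reactants: 8 ring A aldol adduct
Product: 9 bis(silyl ether) ketone (C8 OTBS, C7 OTBS)
Conditions: TBSOTf, 2,6-lutidine, CH2Cl2, −78 to 0 °C
Reagents that add atoms: tert-butyldimethylsilyl triflate, CC(C)(C)[Si](C)(C)OS(=O)(=O)C(F)(F)F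
Why: O-silylation with a silyl triflate and a hindered base protects the C8 hydroxyl so that retro-aldol cleavage is blocked in the basic steps that follow.

Step 6
Reactants: 9 bis(silyl ether) ketone
Product: 10 methyl enol ether (C15=CH–OMe, E/Z mixture)
Conditions: Ph3P(CH2OMe)Cl, KN(SiMe3)2, THF, 0 °C to rt
Reagents that add atoms: (methoxymethyl)triphenylphosphonium chloride, COC[P+](c1ccccc1)(c1ccccc1)c1ccccc1.[Cl-]
Why: Wittig methoxymethylenation homologates the C15 ketone by the carbon that becomes C6, and the enol ether geometry is irrelevant.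

Step 7
Reactants: 10 methyl enol ether
Product: 11 ring A aldehyde (C15–CHO, C15 epimers)
Conditions: Cl3CCO2H, CH2Cl2/H2O, 0 °C
Reagents that add atoms: water, O
Why: Acid-catalysed enol ether hydrolysis should unmask the aldehyde in a short cold treatment that spares both silyl ethers, and the C15 mixture does not matter because C15 is enolized next.

Step 8
Reactants: 11 ring A aldehyde
Product: 12 quaternary aldehyde (C15 bears CH3 trans to the C10–C8 bond and the C6 formyl group cis to it)
Conditions: KOt-Bu, MeI, THF, −78 to 0 °C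
Reagents that add atoms: iodomethane, CI
Why: Enolate C-alkylation of an α-branched aldehyde, in which allylic 1,3-strain in the exocyclic enolate turns the C10 side chain axial so that iodomethane should enter anti to it and set the quaternary C15.

Step 9
Reactants: 12 quaternary aldehyde
Product: 13 (E)-2-methyl enal (C6=C5, C4 formyl)
Conditions: Ph3P=C(CH3)CHO, toluene, 110 °C
Reagents that add atoms: 2-(triphenylphosphoranylidene)propanal, CC(C=O)=P(c1ccccc1)(c1ccccc1)c1ccccc1
Why: Wittig olefination with a stabilized ylide should give the (E)-trisubstituted enal, and the non-enolizable aldehyde cannot epimerize.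

Step 10
Reactants: 13 (E)-2-methyl enal
Product: 14 (E,E)-dienylboronate (pinacol boronate on C3)
Conditions: CrCl2, Cl2CHB(pin), LiI, THF, rt
Reagents that add atoms: 2-(dichloromethyl)-4,4,5,5-tetramethyl-1,3,2-dioxaborolane, ClC(Cl)B1OC(C)(C)C(C)(C)O1
Why: Takai–Utimoto olefination with the geminal dichromium reagent is aldehyde-selective and (E)-selective, which should give the diene with boron in the outside position.

Step 11
Reactants: 14 (E,E)-dienylboronate
Product: 15 primary alcohol (C7–OH, C8 OTBS kept)
Conditions: camphorsulfonic acid (cat.), MeOH/CH2Cl2, 0 °C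
Reagents that add atoms: none
Why: Acid-catalysed methanolysis (selective desilylation) cleaves the primary silyl ether much faster than the hindered secondary one.

Step 12
Reactants: 15 primary alcohol
Product: 16 α-silyloxy aldehyde (C7 formyl)
Conditions: Dess–Martin periodinane, NaHCO3, CH2Cl2, 0 °C to rt
Reagents that add atoms: none
Why: Buffered Dess–Martin oxidation should give the aldehyde without epimerizing the adjacent C8 centre.

Step 13
Reactants: 16 α-silyloxy aldehyde
Product: 17 (Z)-enoate triene (methyl (Z)-enoate C9=C7; (E,E)-dienylboronate)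
Conditions: (CF3CH2O)2P(O)CH2CO2Me, KN(SiMe3)2, 18-crown-6, THF, −78 °C
Reagents that add atoms: methyl bis(2,2,2-trifluoroethyl)phosphonoacetate, COC(=O)CP(=O)(OCC(F)(F)F)OCC(F)(F)F
Why: The Still–Gennari variant of the Horner–Wadsworth–Emmons reaction should give the (Z)-enoate under kinetic control at low temperature.

Step 14
Reactants: 17 (Z)-enoate triene
Product: 18 tricyclic allylboronate methyl ester (A/B cis, B/C trans; C9 ester cis to C8 on ring C; C3 boronate cis to C15 and trans to the ester; C8 OTBS)
Conditions: toluene, BHT (cat.), 110 °C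
Reagents that add atoms: none
Why: Intramolecular Diels–Alder reaction closing rings B and C, in which allylic 1,3-strain of the (Z)-enoate holds H8 in the alkene plane so that the diene tethered through C10 adds to one face (C7 relative to C8), the C5 methyl disfavours the cis-fused transition state so that the B/C fusion should be trans (C6), the (Z)-geometry places the ester cis to C8 (C9), and the (E)-boryl terminus places boron cis to C15 (C3).

Step 15
Reactants: 18 tricyclic allylboronate methyl ester
Product: 19 C3 allylic alcohol (OH trans to the C9 ester)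
Conditions: NaBO3·4H2O, THF/H2O, rt
Reagents that add atoms: sodium perborate, O[B-]1(O)OO[B-](O)(O)OO1.[Na+].[Na+]
Why: Oxidation of the boronate by 1,2-migration from boron to oxygen proceeds with retention and without allylic transposition.

Step 16
Reactants: 19 C3 allylic alcohol
Product: 20 C3 allylic methyl carbonate
Conditions: ClCO2Me, pyridine, DMAP (cat.), CH2Cl2, 0 °C
Reagents that add atoms: methyl chloroformate, COC(=O)Cl
Why: O-acylation gives the axial allylic carbonate that serves as the leaving group for palladium.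

Step 17
Reactants: 20 C3 allylic methyl carbonate
Product: 21 C3-vinyl tricyclic methyl ester (vinyl cis to the C9 ester; C8 OTBS)
Conditions: Pd2(dba)3 (cat.), LiCl, DMF, rt to 40 °C
Reagents that add atoms: tributyl(vinyl)stannane, C=C[Sn](CCCC)(CCCC)CCCC
Why: Palladium-catalysed allylic cross-coupling with a vinylstannane (Stille type), in which ionization anti to the axial carbonate and reductive elimination on the metal face give net inversion at the less substituted allyl terminus C3.

Step 18
Reactants: 21 C3-vinyl tricyclic methyl ester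
Product: 22 tricyclic carboxylic acid (C8 OTBS)
Conditions: Me3SnOH, 1,2-dichloroethane, 80 °C; 5% aq. HCl wash
Reagents that add atoms: trimethyltin hydroxide, C[Sn](C)(C)O
Why: Tin hydroxide-mediated ester hydrolysis is mild enough to cleave the hindered axial methyl ester without enolizing C9.

Step 19
Reactants: 22 tricyclic carboxylic acid
Product: 23 C8-hydroxy carboxylic acid
Conditions: Bu4NF, THF, rt; aq. NaH2PO4
Reagents that add atoms: none
Why: Fluoride desilylation frees the C8 hydroxyl while the carboxylate form keeps C9 from enolizing.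

Step 20
Reactants: 23 C8-hydroxy carboxylic acid; 24 trichloroethylene
Product: 25 C8 (E)-1,2-dichlorovinyl ether carboxylic acid
Conditions: KH, THF, 0 °C; then 24, rt; aq. NaH2PO4 to pH 4
Reagents that add atoms: none
Why: Addition of the potassium alkoxide to dichloroacetylene formed in the flask from trichloroethylene (first stage of the trichloroethylene route to ynol ethers) should give the dichlorovinyl ether, with the carboxylate as a spectator that cannot enolize.

Step 21
Reactants: 25 C8 (E)-1,2-dichlorovinyl ether carboxylic acid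
Product: 27 C-silyl ynol ether silyl ester (C8–O–C≡C–TBS; C1′ TBS ester), via dilithiated alkynyl ether carboxylate 26 (not isolated)
Conditions: n-BuLi (3.5 equiv), THF, −78 to −40 °C; then TBSOTf, −78 to 0 °C; pH 7 buffer, rapid filtration through deactivated silica
Reagents that add atoms: tert-butyldimethylsilyl triflate, CC(C)(C)[Si](C)(C)OS(=O)(=O)C(F)(F)F
Why: Dehydrochlorination to the chloroalkynyl ether and chlorine–lithium exchange (second stage of the trichloroethylene route) give the lithium alkynyl ether at a temperature where butyllithium does not add to the lithium carboxylate, and silylation at carbon and at the carboxylate masks both groups.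

Step 22
Reactants: 28 3-bromofuran
Product: 30 3-(tributylstannyl)furan, via 3-lithiofuran 29 (not isolated)
Conditions: n-BuLi, Et2O, −78 °C; then Bu3SnCl, −78 °C to rt
Reagents that add atoms: tributyltin chloride, CCCC[Sn](Cl)(CCCC)CCCC
Why: Bromine–lithium exchange at −78 °C, where 3-lithiofuran is configurationally stable, followed by stannylation.

Step 23
Reactants: 30 3-(tributylstannyl)furan
Product: 31 2-(pinacolboryl)-4-(tributylstannyl)furan
Conditions: [Ir(OMe)(cod)]2 (cat.), 4,4′-di-tert-butyl-2,2′-bipyridine (cat.), B2pin2, hexane, 50 °C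
Reagents that add atoms: bis(pinacolato)diboron, CC1(C)OB(OC1(C)C)B1OC(C)(C)C(C)(C)O1
Why: Iridium-catalysed C–H borylation of a 3-substituted furan is sterically controlled and should occur at the α-position remote from the bulky stannyl group.

Step 24
Reactants: 32 coumalic acid
Product: 33 3-bromocoumalic acid (3-bromo-2-oxo-2H-pyran-5-carboxylic acid)
Conditions: Br2, AcOH, 60 °C
Reagents that add atoms: bromine, BrBr
Why: Electrophilic bromination of the 2-pyrone by addition–elimination should occur at C3, the only free nucleophilic position when C5 carries the carboxyl group.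

Step 25
Reactants: 33 3-bromocoumalic acid
Product: 34 3-bromo-5-(hydroxymethyl)-2H-pyran-2-one
Conditions: BH3·SMe2, THF, 0 °C to rt; MeOH quench
Reagents that add atoms: none
Why: Borane reduces the carboxylic acid chemoselectively in the presence of the conjugated lactone and the vinylic bromide.

Step 26
Reactants: 34 3-bromo-5-(hydroxymethyl)-2H-pyran-2-one
Product: 35 3-bromo-5-(bromomethyl)-2H-pyran-2-one
Conditions: CBr4, PPh3, CH2Cl2, 0 °C
Reagents that add atoms: carbon tetrabromide, BrC(Br)(Br)Br
Why: Appel bromination converts the primary allylic alcohol into the bromide under neutral conditions.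

Step 27
Reactants: 31 2-(pinacolboryl)-4-(tributylstannyl)furan; 35 3-bromo-5-(bromomethyl)-2H-pyran-2-one
Product: 36 3-bromo-5-{[4-(tributylstannyl)furan-2-yl]methyl}-2H-pyran-2-one
Conditions: Pd(PPh3)4 (cat.), CsF, THF, 45 °C
Reagents that add atoms: none
Why: Suzuki–Miyaura sp2–sp3 coupling in which zerovalent palladium inserts into the allylic C–Br bond faster than into the vinylic C3–Br bond, fluoride-activated boron transfers faster than the β-furyl tin group, and anhydrous fluoride spares the pyrone.

Step 28
Reactants: 27 C-silyl ynol ether silyl ester; 36 3-bromo-5-{[4-(tributylstannyl)furan-2-yl]methyl}-2H-pyran-2-one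
Product: 38 silyl-capped ynol ether bromopyrone furyl ketone, via acid chloride 37 (not isolated)
Conditions: (COCl)2, DMF (cat.), CH2Cl2, 0 °C; evaporate; then 36, Pd2(dba)3 (cat.), P(2-furyl)3, toluene, 50 °C
Reagents that add atoms: none
Why: The silyl ester is converted into the acid chloride without free acid, and a Stille acylation then forms the C1′–furan bond, because the acyl chloride adds to zerovalent palladium faster than the pyrone C–Br bond and no base is present to enolize C9.

Step 29
Reactants: 38 silyl-capped ynol ether bromopyrone furyl ketone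
Product: 39 ethynyl ether bromopyrone furyl ketone (C8–O–C≡CH)
Conditions: Bu4NF, AcOH (1:1), THF, 0 °C
Reagents that add atoms: none
Why: Buffered fluoride desilylation of the alkynylsilane should free the terminal ynol ether without enolizing the ketone or opening the pyrone.

Step 30
Reactants: 39 ethynyl ether bromopyrone furyl ketone
Product: 41 ortho-bromo furano-paracyclophane, via bridged lactone cycloadduct 40 (not isolated)
Conditions: toluene (1 mM, degassed), BHT (cat.), 80 °C, sealed vessel
Reagents that add atoms: none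
Why: The ynol ether adds as the electron-rich 2π partner across C3 and C6 of the electron-poor 3-bromo-2-pyrone in an intramolecular inverse-demand [4+2] cycloaddition (CH terminus to C6, oxygen-bearing carbon to C3), and the bridged lactone 40 then loses CO2 by retro-[4+2] to give the arene. The closest known reactions are pyrone–alkyne Diels–Alder/decarboxylation sequences that build bent paracyclophanes and the cycloadditions of 3-bromo-2-pyrone with electron-rich partners. The benzene ring is closed by the two new C–C bonds of the cycloaddition, and the 13-membered ring is closed in the same event because the partners are already joined through C8–C7–C9–C1′–furan–CH2 (macrocyclization by tethered cycloaddition). No stereocentre is formed, since the bridgehead centres of 40 vanish on aromatization and the neutral conditions leave C9 and the other centres untouched. The step needs para regiochemistry and a cycloaddition faster than retro-ene loss of ketene from the ynol ether: the matched polarity of the two partners sets para, the bromine lowers the pyrone LUMO so that 80 °C should suffice, the only syn β-hydrogen (H7) sits at the trans ring fusion, and aromatization with loss of CO2 pays for bending the arene.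

Step 31
Reactants: 41 ortho-bromo furano-paracyclophane
Product: 42 furano-paracyclophane
Conditions: Bu3SnH, AIBN (cat.), toluene, 80 °C
Reagents that add atoms: none
Why: Radical chain hydrodehalogenation with tin hydride removes the aryl bromide under neutral conditions.

Step 32
Reactants: 42 furano-paracyclophane
Product: 44 γ-hydroxybutenolide cyclophane, via furan endoperoxide 43 (not isolated)
Conditions: O2, methylene blue (cat.), visible light, CH2Cl2, −78 °C; then i-Pr2NEt, −78 to 0 °C
Reagents that add atoms: oxygen, O=O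
Why: [4+2] addition of singlet oxygen across furan C2 and C5 followed by base-induced Kornblum–DeLaMare fragmentation at the only C–H-bearing bridgehead should place the lactone carbonyl next to the acyl-bearing carbon and the hemiketal at the benzyl-bearing carbon.

Step 33
Reactants: 44 γ-hydroxybutenolide cyclophane
Product: 45 CNP0151253.3 (target hydroxy lactam)
Conditions: NH3 (7 M in MeOH), THF, 0 °C to rt
Reagents that add atoms: ammonia, N
Why: Aminolysis of the acylal-type lactone and ring closure of the resulting keto amide (lactam formation) give the hemiaminal, whose configuration should settle by ring–chain equilibration inside the macrocycle.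

**Compound list**

1 | (R)-(+)-pulegone | C[C@@H]1CCC(=C(C)C)C(=O)C1 | starting material
2 | pulegone oxide | C[C@@H]1CCC2(OC2(C)C)C(=O)C1 | intermediate
3 | (5R)-5-methyl-2-(phenylsulfanyl)cyclohexan-1-one | C[C@@H]1CCC(Sc2ccccc2)C(=O)C1 | intermediate
4 | sulfoxide of 3 (not isolated) | C[C@@H]1CCC(S(=O)c2ccccc2)C(=O)C1 | intermediate
5 | (R)-5-methylcyclohex-2-en-1-one | C[C@@H]1CC=CC(=O)C1 | intermediate
6 | (tert-butyldimethylsilyloxy)acetaldehyde | CC(C)(C)[Si](C)(C)OCC=O | starting material
7 | chlorozinc enolate of trans-3,5-dimethylcyclohexanone (not isolated) | C[C@@H]1C[C@@H](C)C=C(O[Zn]Cl)C1 | intermediate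
8 | ring A aldol adduct | CC(C)(C)[Si](C)(C)OC[C@@H](O)[C@H]1[C@H](C)C[C@@H](C)CC1=O | intermediate
9 | bis(silyl ether) ketone | CC(C)(C)[Si](C)(C)OC[C@@H](O[Si](C)(C)C(C)(C)C)[C@H]1[C@H](C)C[C@@H](C)CC1=O | intermediate
10 | methyl enol ether | CC(C)(C)[Si](C)(C)OC[C@@H](O[Si](C)(C)C(C)(C)C)[C@H]1[C@H](C)C[C@@H](C)CC1=COC | intermediate
11 | ring A aldehyde (C15 epimers) | CC(C)(C)[Si](C)(C)OC[C@@H](O[Si](C)(C)C(C)(C)C)[C@H]1[C@H](C)C[C@@H](C)CC1C=O | intermediate
12 | quaternary aldehyde | CC(C)(C)[Si](C)(C)OC[C@@H](O[Si](C)(C)C(C)(C)C)[C@H]1[C@H](C)C[C@@H](C)C[C@@]1(C)C=O | intermediate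
13 | (E)-2-methyl enal | CC(C)(C)[Si](C)(C)OC[C@@H](O[Si](C)(C)C(C)(C)C)[C@H]1[C@H](C)C[C@@H](C)C[C@@]1(C)/C=C(C)/C=O | intermediate
14 | (E,E)-dienylboronate | CC(C)(C)[Si](C)(C)OC[C@@H](O[Si](C)(C)C(C)(C)C)[C@H]1[C@H](C)C[C@@H](C)C[C@@]1(C)/C=C(C)/C=C/B2OC(C)(C)C(C)(C)O2 | intermediate
15 | primary alcohol | OC[C@@H](O[Si](C)(C)C(C)(C)C)[C@H]1[C@H](C)C[C@@H](C)C[C@@]1(C)/C=C(C)/C=C/B2OC(C)(C)C(C)(C)O2 | intermediate
16 | α-silyloxy aldehyde | O=C[C@@H](O[Si](C)(C)C(C)(C)C)[C@H]1[C@H](C)C[C@@H](C)C[C@@]1(C)/C=C(C)/C=C/B2OC(C)(C)C(C)(C)O2 | intermediate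
17 | (Z)-enoate triene | COC(=O)/C=C\[C@@H](O[Si](C)(C)C(C)(C)C)[C@H]1[C@H](C)C[C@@H](C)C[C@@]1(C)/C=C(C)/C=C/B2OC(C)(C)C(C)(C)O2 | intermediate
18 | tricyclic allylboronate methyl ester | CC1(C)OB(OC1(C)C)[C@H]2[C@H](C(=O)OC)[C@@H]3[C@@H](O[Si](C)(C)C(C)(C)C)[C@H]4[C@H](C)C[C@@H](C)C[C@@]4(C)[C@H]3C(C)=C2 | intermediate
19 | C3 allylic alcohol | O[C@H]1[C@H](C(=O)OC)[C@@H]2[C@@H](O[Si](C)(C)C(C)(C)C)[C@H]3[C@H](C)C[C@@H](C)C[C@@]3(C)[C@H]2C(C)=C1 | intermediate
20 | C3 allylic methyl carbonate | COC(=O)O[C@H]1[C@H](C(=O)OC)[C@@H]2[C@@H](O[Si](C)(C)C(C)(C)C)[C@H]3[C@H](C)C[C@@H](C)C[C@@]3(C)[C@H]2C(C)=C1 | intermediate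
21 | C3-vinyl tricyclic methyl ester | C=C[C@@H]1[C@H](C(=O)OC)[C@@H]2[C@@H](O[Si](C)(C)C(C)(C)C)[C@H]3[C@H](C)C[C@@H](C)C[C@@]3(C)[C@H]2C(C)=C1 | intermediate
22 | tricyclic carboxylic acid (C8 OTBS) | C=C[C@@H]1[C@H](C(=O)O)[C@@H]2[C@@H](O[Si](C)(C)C(C)(C)C)[C@H]3[C@H](C)C[C@@H](C)C[C@@]3(C)[C@H]2C(C)=C1 | intermediate
23 | C8-hydroxy carboxylic acid | C=C[C@@H]1[C@H](C(=O)O)[C@@H]2[C@@H](O)[C@H]3[C@H](C)C[C@@H](C)C[C@@]3(C)[C@H]2C(C)=C1 | intermediate
24 | trichloroethylene | ClC=C(Cl)Cl | starting material
25 | C8 (E)-1,2-dichlorovinyl ether carboxylic acid | C=C[C@@H]1[C@H](C(=O)O)[C@@H]2[C@@H](O/C(Cl)=C\Cl)[C@H]3[C@H](C)C[C@@H](C)C[C@@]3(C)[C@H]2C(C)=C1 | intermediate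
26 | dilithiated alkynyl ether carboxylate (not isolated) | C=C[C@@H]1[C@H](C(=O)O[Li])[C@@H]2[C@@H](OC#C[Li])[C@H]3[C@H](C)C[C@@H](C)C[C@@]3(C)[C@H]2C(C)=C1 | intermediate
27 | C-silyl ynol ether silyl ester | C=C[C@@H]1[C@H](C(=O)O[Si](C)(C)C(C)(C)C)[C@@H]2[C@@H](OC#C[Si](C)(C)C(C)(C)C)[C@H]3[C@H](C)C[C@@H](C)C[C@@]3(C)[C@H]2C(C)=C1 | intermediate
28 | 3-bromofuran | Brc1ccoc1 | starting material
29 | 3-lithiofuran (not isolated) | [Li]c1ccoc1 | intermediate
30 | 3-(tributylstannyl)furan | CCCC[Sn](CCCC)(CCCC)c1ccoc1 | intermediate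
31 | 2-(pinacolboryl)-4-(tributylstannyl)furan | CCCC[Sn](CCCC)(CCCC)c1coc(B2OC(C)(C)C(C)(C)O2)c1 | intermediate
32 | coumalic acid | OC(=O)c1ccc(=O)oc1 | starting material
33 | 3-bromocoumalic acid | OC(=O)c1cc(Br)c(=O)oc1 | intermediate
34 | 3-bromo-5-(hydroxymethyl)-2H-pyran-2-one | OCc1cc(Br)c(=O)oc1 | intermediate
35 | 3-bromo-5-(bromomethyl)-2H-pyran-2-one | BrCc1cc(Br)c(=O)oc1 | intermediate
36 | 3-bromo-5-{[4-(tributylstannyl)furan-2-yl]methyl}-2H-pyran-2-one | CCCC[Sn](CCCC)(CCCC)c1coc(Cc2cc(Br)c(=O)oc2)c1 | intermediate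
37 | acid chloride of the C-silyl ynol ether (not isolated) | C=C[C@@H]1[C@H](C(Cl)=O)[C@@H]2[C@@H](OC#C[Si](C)(C)C(C)(C)C)[C@H]3[C@H](C)C[C@@H](C)C[C@@]3(C)[C@H]2C(C)=C1 | intermediate
38 | silyl-capped ynol ether bromopyrone furyl ketone | C=C[C@@H]1[C@H](C(=O)c4coc(Cc5cc(Br)c(=O)oc5)c4)[C@@H]2[C@@H](OC#C[Si](C)(C)C(C)(C)C)[C@H]3[C@H](C)C[C@@H](C)C[C@@]3(C)[C@H]2C(C)=C1 | intermediate
39 | ethynyl ether bromopyrone furyl ketone | C=C[C@@H]1[C@H](C(=O)c4coc(Cc5cc(Br)c(=O)oc5)c4)[C@@H]2[C@@H](OC#C)[C@H]3[C@H](C)C[C@@H](C)C[C@@]3(C)[C@H]2C(C)=C1 | intermediate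
40 | bridged lactone cycloadduct (not isolated; bridgehead configuration of no consequence) | C=C[C@H]1C=C(C)[C@H]2[C@H]3[C@@H](OC4=CC5OC(=O)C4(Br)C=C5Cc4cc(co4)C(=O)[C@@H]13)[C@H]1[C@H](C)C[C@@H](C)C[C@]12C | intermediate
41 | ortho-bromo furano-paracyclophane | C=C[C@H]1C=C(C)[C@H]2[C@H]3[C@@H](Oc4ccc(cc4Br)Cc4cc(co4)C(=O)[C@@H]13)[C@H]1[C@H](C)C[C@@H](C)C[C@]12C | intermediate
42 | furano-paracyclophane | C=C[C@H]1C=C(C)[C@H]2[C@H]3[C@@H](Oc4ccc(cc4)Cc4cc(co4)C(=O)[C@@H]13)[C@H]1[C@H](C)C[C@@H](C)C[C@]12C | intermediate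
43 | furan endoperoxide (not isolated) | C=C[C@H]1C=C(C)[C@H]2[C@H]3[C@@H](Oc4ccc(cc4)CC45C=C(C(O4)OO5)C(=O)[C@@H]13)[C@H]1[C@H](C)C[C@@H](C)C[C@]12C | intermediate
44 | γ-hydroxybutenolide cyclophane (hemiketal epimers) | C=C[C@H]1C=C(C)[C@H]2[C@H]3[C@@H](Oc4ccc(cc4)CC4(O)C=C(C(=O)O4)C(=O)[C@@H]13)[C@H]1[C@H](C)C[C@@H](C)C[C@]12C | intermediate
45 | CNP0151253.3 | C=C[C@H]1C=C(C)[C@H]2[C@H]3[C@@H](Oc4ccc(cc4)C[C@@]4(O)C=C(C(=O)N4)C(=O)[C@@H]13)[C@H]1[C@H](C)C[C@@H](C)C[C@]12C | target

**Count and risks**

Total: 33 steps. Longest linear sequence: 27 steps (steps 1–21 and 28–33).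

Steps most likely to fail:

1. Step 30. The ynol ether may fragment by retro-ene loss of ketene, or react between molecules, before the strained 13-membered transition state is reached. Fallback: it sets out from acid 22 and returns at 42, closing the macrocycle at the C8–O–aryl bond on a preformed arene. Boronate 31 is coupled at the benzylic position of 4-bromobenzyl bromide (Pd(PPh3)4, CsF) to give 2-(4-bromobenzyl)-4-(tributylstannyl)furan F1. Acid 22 is converted with 1-chloro-N,N,2-trimethylpropenylamine into the acid chloride of 22 F2, which acylates F1 (Pd2(dba)3, P(2-furyl)3) to give the C8-silyloxy 4-bromobenzyl furyl ketone F3. HF·pyridine gives the C8-hydroxy 4-bromobenzyl furyl ketone F4. An intramolecular Ullmann etherification (CuI, 3,4,7,8-tetramethyl-1,10-phenanthroline, Cs2CO3, toluene, 110 °C, high dilution) then gives 42; this macro-etherification is established for cyclophanes of this family, though it bends the arene without the help of aromatization.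

2. Step 14. Discrimination between the trans-fused and cis-fused transition states may be poor, or the (Z)-enoate may isomerize before cyclization.

3. Step 28. The chloroiminium reagent or the acid chloride may attack the electron-rich silyl ynol ether, or the hindered acylpalladium may lose CO before transmetalation. Fallback: it sets out from 27 and returns at 38 through a thioester instead of an acid chloride. Mild hydrolysis of the silyl ester (K2CO3, MeOH/H2O, 0 °C, pH 7 buffer) gives the C-silyl ynol ether carboxylic acid F5. 2,2′-Dipyridyl disulfide and PPh3 give the S-(2-pyridyl) thioester F6 under neutral conditions. A Liebeskind–Srogl coupling with stannane 36 (Pd(PPh3)4, CuO2CC4H3S, THF, 50 °C, no base) then gives 38.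

**Further compounds**

F1 | step 30 | 2-(4-bromobenzyl)-4-(tributylstannyl)furan | CCCC[Sn](CCCC)(CCCC)c1coc(Cc2ccc(Br)cc2)c1
F2 | step 30 | acid chloride of 22 | C=C[C@@H]1[C@H](C(Cl)=O)[C@@H]2[C@@H](O[Si](C)(C)C(C)(C)C)[C@H]3[C@H](C)C[C@@H](C)C[C@@]3(C)[C@H]2C(C)=C1
F3 | step 30 | C8-silyloxy 4-bromobenzyl furyl ketone | C=C[C@@H]1[C@H](C(=O)c4coc(Cc5ccc(Br)cc5)c4)[C@@H]2[C@@H](O[Si](C)(C)C(C)(C)C)[C@H]3[C@H](C)C[C@@H](C)C[C@@]3(C)[C@H]2C(C)=C1
F4 | step 30 | C8-hydroxy 4-bromobenzyl furyl ketone | C=C[C@@H]1[C@H](C(=O)c4coc(Cc5ccc(Br)cc5)c4)[C@@H]2[C@@H](O)[C@H]3[C@H](C)C[C@@H](C)C[C@@]3(C)[C@H]2C(C)=C1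
F5 | step 28 | C-silyl ynol ether carboxylic acid | C=C[C@@H]1[C@H](C(=O)O)[C@@H]2[C@@H](OC#C[Si](C)(C)C(C)(C)C)[C@H]3[C@H](C)C[C@@H](C)C[C@@]3(C)[C@H]2C(C)=C1
F6 | step 28 | S-(2-pyridyl) thioester | C=C[C@@H]1[C@H](C(=O)Sc4ccccn4)[C@@H]2[C@@H](OC#C[Si](C)(C)C(C)(C)C)[C@H]3[C@H](C)C[C@@H](C)C[C@@]3(C)[C@H]2C(C)=C1
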